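The substrate sits in a first phase and the reagent in a second, and you want to know which of two flasks, teal or violet, ends with more target.

| flask | substrate | reagent in the second phase | remark | time | volume of the second phase over the first |
|---|---|---|---|---|---|
| midnight | 1.2 M | 1.7 M | run made earlier |  |  |
| spring | 1.2 M | 1.5 M | run made earlier |  |  |
| noon | 1.2 M | 2 M | run made earlier |  |  |
| teal | 1.2 M | 2.00 M |  | 1.5 min | 1.0 |
| violet | 1.2 M | 1.44 M |  | 2.5 min | 1.0 |

| run | time / min | target / % | substrate / % |
|---|---|---|---|
| midnight | 0.667 | 44.6 | 55.9 |
| midnight | 1.33 | 69.8 | 31.3 |
| midnight | 2.00 | 82.4 | 16.8 |
| midnight | 2.50 | 90.0 | 12.3 |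
| spring | 0.333 | 21.1 | 79.7 |
| spring | 0.833 | 49.6 | 51.8 |
| spring | 1.50 | 68.5 | 32.1 |
| spring | 2.50 | 83.6 | 18.2 |
| noon | 0.667 | 49.8 | 48.8 |
| noon | 1.33 | 76.1 | 23.1 |
| noon | 2.00 | 87.3 | 11.3 |
| noon | 2.50 | 95.5 | 6.7 |

(scatter of a reading: 1 percentage point)

- in the second phase: reagent in the second phase; everything else is in the first
- charges count per volume of the first phase; a concentration in a rate is the amount of a species over the volume of its own phase; every rate counts per litre of the first phase
- the earlier runs hold the two phases in the same ratio of volumes as the flask asked about

- the flask that ends with the higher amount of target, in percent of the substrate charged, or "neither" when 2 percentage points or less lies between them (teal / violet / neither)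
- final target, as a percentage of the substrate charged, in teal
- final target, as a percentage of the substrate charged, in violet

Build the flask up piece by piece. Take first the main step, substrate plus reagent to target, with the reagent's level held steady, so that substrate falls exponentially (pseudo-first-order). The logarithm of charged over left, divided by time, is then 1.08 /min at the last reading of the noon run; this decay constant k is what you carry. The first noon reading gives 1.08 /min, about the same. Teal has noon's charge, so after 1.5 min its target should be 80.2 %.

Now let the second phase drain. If one reagent goes per substrate, that target costs teal 0.963 M of reagent, leaving 51.9 % of its charge or less. Yet k did not sag across the noon run, so this addition leaves teal's number where it was.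

Last comes the charge. The spring run's final reading, at violet's time, gives k = 0.681 /min, lower than noon's. Between the two runs k goes as the charge to the power 1.60, steeper than proportion. Spring's k also sags, from 0.758 /min at 1.50 min, and its last reading already holds that sag. Scaled to 1.44 M, k becomes 0.638 /min, so after 2.5 min violet's target should be 79.7 %. The products of k and time are 1.62 for teal and 1.59 for violet, so my gap of 0.52 percentage points stays under the margin: neither.

The forecast, which finds “almost no slowing as reagent is used up”, says 80 % for teal, 80.5 % for violet, and neither.

The flask gives 80.7 % in teal and 81.3 % in violet, so the answer is neither.

    2 reagent in the reaction phase → self-condensation product (k = 0.110 /M/s)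
    substrate + reagent in the reaction phase → target (k = 0.160 /M/s)
    reagent in the reaction phase ⇌ reagent in the second phase, rate k3*([reagent in the reaction phase] - [reagent in the second phase]/K3) per volume of the first phase (partition coefficient = 1.70, kL = 0.0260 /s)

In teal at 0.504 min, the main step gives the reagent in the reaction phase a half-life of 0.10 min, shorter than the substrate's 0.60 min, and that reagent is made 1.00 times as fast as it is used up, each step taken net. In this quasi-steady state of teal, c(reagent in the reaction phase) stands at 0.121 M at 0.750 min and 0.115 M at 1.50 min, and the main step's constant times that last level is 1.11 /min, beside the carried 1.08 /min. A neighbour of teal charged with 0.30 M of substrate stands at 0.181 M, and its k, from 6.0 % left at 1.50 min, is 1.87 /min.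

The numbers in the tables stem from a simulated flask with constants of no real substance.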